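## The problem

The target 25 is a guai-1(10)-ene ester: a cyclopentane (ring A: C1, C2, C3, C4, C5) fused at C1 and C5 to a seven-membered ring (C1, C5, C6, C7, C8, C9, C10), with the tetrasubstituted C1=C10 alkene in place of one ring-fusion stereocentre. Five contiguous stereocentres remain: C4 (tertiary carbinol), C5, C6 (free carbinol), C7 (isopropyl) and C8 (4-hydroxybenzoate). With the face of H-5 called α they are 4α-methyl/4β-OH, 6β-OH, 7β-isopropyl and 8α-O, i.e. (4S,5S,6R,7S,8S). O4 and O6 are syn across C5 and can both be set by attack on the convex face of a folded cis-bicycle, and O6 can then deliver hydride to C8 to give the anti relationship. C7 lies between two oxygenated carbons, is epimerisable whenever C6 or C8 is a carbonyl group, and stands cis to O6, so it has to be fixed early by reagent control and kept away from enolising conditions. The fragile points are the β,γ-unsaturated ketone stage (the C1=C10 alkene can slip into conjugation), the β-hydroxy ketones (retro-aldol, dehydration), the tertiary C4 alcohol, the 1,3-diol monoester (acyl migration) and the free phenol. The enabling feature appears at the C8 ketone level: C8(=O), C9 and C10=C1 form a β,γ-unsaturated ketone, and moving the acyl carbon C8 from C9 back to C1 contracts the seven-membered ring to a cyclopentanone (ring B: C8, C1, C5, C6, C7) whose α-carbon C1 is quaternary and carries an isopropenyl group (C10, C9 and the C10 methyl).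

## Retrosynthesis

**Ester and phenol.** The C8–O acyl bond of 25 is cut last: acetate 24 comes from triol 22 and 4-acetoxybenzoyl chloride 23. The arene enters late because C8 must be a ketone for the key step, and a second chromophore and a labile ester are best kept out of the photolysis and hydride steps. The forward step must pick O8 out of three hydroxyls, and the phenolic acetate must leave without touching the benzoate.

**C8 carbinol.** The C8–H bond of 22 is cut to give dihydroxy ketone 21, which is acetonide 20 without its acetal. A free O6 is wanted here because it can deliver hydride to C8 from its own face, which gives the anti (8α) alcohol. An external hydride on the seven-membered ring has no comparable bias.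

**Ring contraction (key cut).** In 20 the C8–C9 bond is cut and C8 is rejoined to C1, giving diquinane ketone 19. This is preferred over cuts through the ring fusion because it creates no stereocentre. C4–C7 sit on a rigid cis-bicyclo[3.3.0]octane where they are easier to control than on a cycloheptene, and the quaternary C1 is an asset rather than a burden. The forward reaction must cleave C8–C1 and not C8–C7, rebond at C9, and stay in the singlet manifold.

**Oxidation levels on the diquinane.** 19 is traced through alcohol 18, silyl ether 17 and diol 16 to hydroxy ketone 15. The C8 oxygen is carried as a silyl ether until late because it is the control element of the next cut. The syn O4/O6 diol is tied up as one acetonide, and C6 is derived from a ketone by convex-face hydride.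

**Both rings joined.** In 15 the C1–C10 and C4–C5 bonds are cut, giving cyclopentenone 12 and isopropenylmagnesium bromide 13. The neighbouring cut would add the isopropenyl group to a ring A enone that carries a C6–C8 side chain. That needs oxygen on a neopentyl C8 and lets an open-chain stereocentre decide the face at C1. Here the C8 silyloxy group sits on the ring next to C1 and steers the cuprate anti, the enolate is formed only at C5, and the C4 tertiary carbinol is the direct aldol product of a methyl ketone. The precursor is monocyclic with two stereocentres.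

**Ring B.** The C1=C5 alkene of 12 (via its ketal 11) is cut by retro-metathesis to dienone 10. Metathesis is neutral, so the base-sensitive β-silyloxy ketone and the cis C7/C8 pair survive. An aldol condensation of a 1,4-diketone would expel the C8 oxygen.

**C7–C8 bond.** 10 comes via Weinreb amides 9 and 8 from aldol adduct 7, which is cut at C7–C8 into enal 4 and the isovaleryl imide 5. An auxiliary-controlled anti-aldol sets C7 and the temporary C8 centre in one step from achiral and commercial partners. The anti array becomes the cis pair on ring B.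

**Enal.** 4 is the α-methylenation product of aldehyde 3, made by formylating the Grignard reagent of chloro ketal 1.

## Roads not taken

Alternative 1: The seven-membered ring is cut back to a benzene ring. C5 is detached from C1 and C6, leaving diazoketone A1, an arene that already carries the C10 methyl, the C7 isopropyl and a C8 methoxy group. In the forward sense Rh2(S-PTTL)4 generates a carbene at C5 that cyclopropanates the arene C1–C6 bond. Six-electron ring opening then gives dihydroazulenone A2, closing ring A and expanding the arene in one step.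
- Merits: in step count to the bicyclic skeleton this road is clearly better than the chosen one. All carbons are in place within a few steps from a cheap aromatic, and C5 is set by a catalyst.
- Weak points: they come after the key step. In A2, C6 and C7 are sp2 carbons, so O6 and the C7 hydrogen must be added to a triene with regio- and facial control. C5 is α to the C4 ketone and doubly allylic, so it can racemise and the triene can undergo 1,5-hydrogen shifts. The carbene must also choose the C1–C6 over the C1–C10 bond.
- Comparison: the chosen plan is much longer up to 19. Against that, C4–C7 are fixed on a rigid diquinane before the ring is expanded, and the expansion leaves C8 and C10 at the right oxidation level with nothing to reduce.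

Alternative 2: C1–C5, C2–C3 and C3–C4 are cut, giving acyclic allenyne A3, in which C6, C7 and C8 already carry their silyloxy and isopropyl groups. With [Rh(CO)2Cl]2 the alkyne, the terminal allene double bond and a carbonyl unit combine in an allenic Pauson–Khand reaction to dienone A4. This forms ring A and the seven-membered ring together, with C1=C10 in place.
- Merits: the route is convergent, and the C6–C8 triad is made by open-chain aldol chemistry. The ring-forming step is catalytic and thermal, and in that respect at least as good as a photolysis that has to be run to a photostationary state.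
- Weak points: the carbonyl arrives at C3, where the target has a methylene, while C4 needs a tertiary hydroxyl and C5 a hydrogen. The C4=C5 enone must be hydrated at its α-carbon and the C3 oxygen removed, with C5 set relative to C6 on a flexible ring and the C1=C10 alkene of a dienone left alone.
- Comparison: these corrections cost about as many steps as ring B costs in the chosen route. The chosen plan sets C4 and C5 in one aldol on a cyclopentanone and never has oxygen at C3.

Alternative 3: The seven-membered ring is cut at C9–C10 and C5–C6 into vinyldiazoacetate A5 (ring A with the C4 carbinol, C10 as carbenoid carbon bearing an ester) and siloxydiene A6 (C6–C9 with the isopropyl group on C7). Rh2(R-DOSP)4 gives cyclopropanation at the terminal C8=C9 alkene, and the divinylcyclopropane (Cope) rearrangement delivers cycloheptadiene ester A7 with C5 and C6 set through the boat transition state.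
- Merits: this is the most convergent road, with two fragments of similar size, and it is probably shorter to the bicyclic stage. Its control of C5/C6 is as good as that of the chosen route.
- Weak points: A5 is already chiral, so catalyst and substrate preferences must match. C10 emerges as an ester that has to be reduced to a methyl group next to a tetrasubstituted alkene. C7=C8 must be turned into 7α-H and 8α-O, an anti-Markovnikov hydration with the hydrogen delivered trans to the neighbouring silyloxy group.
- Comparison: in the chosen route C10 is a methyl group and C8 a ketone directly after the key step, and C7 is fixed at the first C–C bond formation. The price is a linear preparation of 19 and recycling in the photolysis.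

Key step: step 14

Conventions and one assumption: guaiane numbers are kept for every intermediate. α is the face of H-5 and of the angular isopropenyl group (convex face of the diquinanes), β the opposite (concave) face. The magnesium-catalysed anti-aldol of 5 is assumed to follow the facial sense of the chelated Z-enolate (attack anti to the benzyl group, as in alkylations of 5); if the opposite sense were found, the enantiomeric auxiliary would be used.

Step 1
Reactants: 1 2-(3-chloropropyl)-2-methyl-1,3-dioxolane
Product: 3 4-(2-methyl-1,3-dioxolan-2-yl)butanal, via Grignard reagent 2 (not isolated)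
Conditions: Mg, BrCH2CH2Br (cat.), THF, reflux; then DMF, 0 °C; aq. NH4Cl
Reagents that add atoms: N,N-dimethylformamide, CN(C)C=O
Why: Grignard formation from the primary chloride and formylation with DMF (Bouveault aldehyde synthesis); the ketal is inert to the organomagnesium reagent and to the buffered work-up.

Step 2
Reactants: 3 4-(2-methyl-1,3-dioxolan-2-yl)butanal
Product: 4 2-methylidene-4-(2-methyl-1,3-dioxolan-2-yl)butanal
Conditions: 37% aq. CH2O, pyrrolidine (10 mol %), propanoic acid (10 mol %), i-PrOH, 45 °C
Reagents that add atoms: formaldehyde, C=O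
Why: Amine/acid-catalysed Mannich condensation with formaldehyde and elimination (organocatalytic α-methylenation of aldehydes) should give the α-substituted acrolein; no stereocentre is formed.

Step 3
Reactants: 4 2-methylidene-4-(2-methyl-1,3-dioxolan-2-yl)butanal; 5 (4S)-4-benzyl-3-(3-methylbutanoyl)-1,3-oxazolidin-2-one
Product: 7 (4S)-4-benzyl-3-[(2R,3S)-3-hydroxy-4-methylidene-6-(2-methyl-1,3-dioxolan-2-yl)-2-(propan-2-yl)hexanoyl]-1,3-oxazolidin-2-one, via trimethylsilyl ether 6 (not isolated)
Conditions: MgCl2 (20 mol %), Et3N, Me3SiCl, EtOAc, 23 °C; then Et3N·3HF, THF, 0 °C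
Reagents that add atoms: none
Why: Magnesium-halide-catalysed anti-aldol of an N-acyloxazolidinone (Evans anti-aldol) with a non-enolisable enal: the chelated Z-enolate should be attacked anti to the benzyl group through a boat transition state, setting C7 (2R) and the temporary C8 centre (3S) anti to each other; Et3N·3HF then removes the trimethylsilyl group without touching the ketal.

Step 4
Reactants: 7 (4S)-4-benzyl-3-[(2R,3S)-3-hydroxy-4-methylidene-6-(2-methyl-1,3-dioxolan-2-yl)-2-(propan-2-yl)hexanoyl]-1,3-oxazolidin-2-one
Product: 8 (2R,3S)-3-hydroxy-N-methoxy-N-methyl-4-methylidene-6-(2-methyl-1,3-dioxolan-2-yl)-2-(propan-2-yl)hexanamide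
Conditions: MeNH(OMe)·HCl, AlMe3, CH2Cl2, −10 → 0 °C
Reagents that add atoms: N,O-dimethylhydroxylamine hydrochloride, CNOC.Cl
Why: Aluminium-amide transamination of a β-hydroxy imide (Weinreb amide formation) is assisted by chelation of the free hydroxyl and releases the auxiliary without epimerising C7.

Step 5
Reactants: 8 (2R,3S)-3-hydroxy-N-methoxy-N-methyl-4-methylidene-6-(2-methyl-1,3-dioxolan-2-yl)-2-(propan-2-yl)hexanamide
Product: 9 (2R,3S)-3-(tert-butyldimethylsilyloxy)-N-methoxy-N-methyl-4-methylidene-6-(2-methyl-1,3-dioxolan-2-yl)-2-(propan-2-yl)hexanamide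
Conditions: t-BuMe2SiOTf, 2,6-lutidine, CH2Cl2, −78 → 0 °C
Reagents that add atoms: tert-butyldimethylsilyl trifluoromethanesulfonate, CC(C)(C)[Si](C)(C)OS(=O)(=O)C(F)(F)F
Why: Silyl triflate silylation of a hindered allylic alcohol; this silyl ether later directs the cuprate and should survive Grignard addition, metathesis and mild acid.

Step 6
Reactants: 9 (2R,3S)-3-(tert-butyldimethylsilyloxy)-N-methoxy-N-methyl-4-methylidene-6-(2-methyl-1,3-dioxolan-2-yl)-2-(propan-2-yl)hexanamide
Product: 10 (4R,5S)-5-(tert-butyldimethylsilyloxy)-6-methylidene-8-(2-methyl-1,3-dioxolan-2-yl)-4-(propan-2-yl)oct-1-en-3-one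
Conditions: CH2=CHMgBr, THF, −20 → 0 °C; inverse quench into cold aq. NH4Cl
Reagents that add atoms: vinylmagnesium bromide, C=C[Mg]Br
Why: Weinreb ketone synthesis: the chelated tetrahedral intermediate prevents over-addition and shields the α-stereocentre C7 until the cold buffered quench.

Step 7
Reactants: 10 (4R,5S)-5-(tert-butyldimethylsilyloxy)-6-methylidene-8-(2-methyl-1,3-dioxolan-2-yl)-4-(propan-2-yl)oct-1-en-3-one
Product: 11 (4S,5R)-4-(tert-butyldimethylsilyloxy)-3-[2-(2-methyl-1,3-dioxolan-2-yl)ethyl]-5-(propan-2-yl)cyclopent-2-en-1-one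
Conditions: second-generation Grubbs catalyst (5 mol %), CH2Cl2, 40 °C
Reagents that add atoms: none
Why: Ring-closing metathesis of the vinyl ketone with the 1,1-disubstituted alkene should close ring B (C6, C5, C1, C8, C7) as a 3-substituted cyclopent-2-enone with loss of ethene; C7 and C8 are untouched and are now cis on the ring.

Step 8
Reactants: 11 (4S,5R)-4-(tert-butyldimethylsilyloxy)-3-[2-(2-methyl-1,3-dioxolan-2-yl)ethyl]-5-(propan-2-yl)cyclopent-2-en-1-one
Product: 12 (4S,5R)-4-(tert-butyldimethylsilyloxy)-3-(3-oxobutyl)-5-(propan-2-yl)cyclopent-2-en-1-one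
Conditions: PPTS, acetone/H2O (10:1), 40 °C
Reagents that add atoms: water, O
Why: Acid-catalysed ketal hydrolysis unmasks the C4 methyl ketone; PPTS should be too weak to cleave the secondary silyl ether or to enolise C7 appreciably.

Step 9
Reactants: 12 (4S,5R)-4-(tert-butyldimethylsilyloxy)-3-(3-oxobutyl)-5-(propan-2-yl)cyclopent-2-en-1-one; 13 isopropenylmagnesium bromide
Product: 15 cis-diquinane 8β-(tert-butyldimethylsilyloxy)-4β-hydroxy-1α-isopropenyl-7β-isopropyl-4α-methyl-5αH-bicyclo[3.3.0]octan-6-one (guaiane numbers; ring A C1–C5; ring B C1/C5/C6/C7/C8), via magnesium enolate 14 (not isolated)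
Conditions: 13 (3 equiv), CuBr·SMe2 (1.5 equiv), THF/Me2S, −78 °C [(CH2=C(CH3))2CuMgBr]; add 12, −78 → −20 °C; aq. NH4Cl/NH3
Reagents that add atoms: none
Why: Tandem cuprate conjugate addition–intramolecular aldol onto a pendant ketone: the isopropenyl group should add to C1 anti to the adjacent 8β-silyloxy and the 7β-isopropyl groups (the usual trans selectivity of 4-silyloxycyclopentenones); the regiodefined C5 enolate 14 then attacks the methyl ketone on the β face (5-exo-trig, enolexo; only cis fusion is possible) through a metal-bridged transition state that holds O4 syn to the C6 carbonyl, so C1, C5 and C4 (4α-methyl, 4β-OH) are set in one operation.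

Step 10
Reactants: 15 cis-diquinane hydroxy ketone (C6 ketone, 4β-OH, 8β-silyl ether)
Product: 16 cis-diquinane 8β-(tert-butyldimethylsilyloxy)-1α-isopropenyl-7β-isopropyl-4α-methyl-5αH-bicyclo[3.3.0]octane-4β,6β-diol
Conditions: NaBH4, MeOH/CH2Cl2, −78 → −40 °C
Reagents that add atoms: none
Why: Hydride should attack the C6 ketone from the open convex α face, giving the concave 6β-alcohol syn to O4; the low temperature guards the tertiary aldol against retro-aldol cleavage.

Step 11
Reactants: 16 diquinane 4β,6β-diol 8β-silyl ether
Product: 17 4β,6β-O-isopropylidene acetal of 16 (six-membered acetonide across C4–C5–C6; 8β-silyl ether retained)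
Conditions: Me2C(OMe)2, PPTS (cat.), CH2Cl2, 23 °C
Reagents that add atoms: 2,2-dimethoxypropane, COC(C)(C)OC
Why: The syn-1,3-diol on the concave face should close to an isopropylidene acetal by acid-catalysed transacetalisation, protecting both hydroxyls with one small, photochemically inert group that is orthogonal to the silyl ether.

Step 12
Reactants: 17 acetonide silyl ether
Product: 18 cis-diquinane 4β,6β-O-isopropylidene-1α-isopropenyl-7β-isopropyl-4α-methyl-5αH-bicyclo[3.3.0]octane-4β,6β,8β-triol (free 8β-OH)
Conditions: Bu4NF, THF, 23 → 45 °C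
Reagents that add atoms: none
Why: Fluoride cleaves the silyl ether; acetonide and alkene are inert.

Step 13
Reactants: 18 acetonide 8β-alcohol
Product: 19 cis-diquinane ketone 4β,6β-O-isopropylidene-4β,6β-dihydroxy-1α-isopropenyl-7β-isopropyl-4α-methyl-5αH-bicyclo[3.3.0]octan-8-one
Conditions: Dess–Martin periodinane, NaHCO3, CH2Cl2, 0 → 23 °C
Reagents that add atoms: none
Why: Buffered Dess–Martin oxidation is non-enolising, so C7 should keep its configuration; C1 is quaternary, so the β,γ-alkene cannot move into conjugation.

Step 14
Reactants: 19 cis-diquinane ketone (C8 ketone, angular isopropenyl on C1)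
Product: 20 4β,6β-O-isopropylidene-4β,6β-dihydroxy-5αH,7αH-guai-1(10)-en-8-one
Conditions: hν (300 nm, Pyrex), degassed benzene (5 mM), 15 °C, to the photostationary state; recovered 19 recycled
Reagents that add atoms: none
Why: Direct n→π* excitation of the β,γ-unsaturated ketone should lead to Norrish type 1 cleavage of C8–C1, giving an acyl radical at C8 and an allyl radical (C1–C10–C9) held together by the C7–C6–C5 tether; rebonding of C8 to C9 completes a 1,3-acyl shift, the known photoreaction of β,γ-unsaturated ketones that expands 2-alkenylcycloalkanones by two carbons. The seven-membered ring closes by radical-pair recombination at the distal allyl carbon C9 (formally a 7-endo closure on the allyl unit), and the new alkene is the tetrasubstituted C1=C10 bond. No stereocentre is created: C1 is erased and C4, C5, C6 and C7 are bystanders. Cleavage at C8–C1 rather than C8–C7 is secured by C1 being quaternary and allylic, whereas C7 would give an unstabilised secondary radical. Recombination at C1 only regenerates 19, so the mixture moves to a photostationary state that should favour the less strained 20 with its more substituted alkene, and 19 is recycled. Irradiation near 300 nm without a sensitiser keeps the reaction out of the lowest triplet, from which the oxa-di-π-methane (1,2-acyl shift) path would start; high dilution and moderate conversion per pass limit decarbonylation and Norrish type 2 abstraction. The acetonide adds no competing chromophore.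

Step 15
Reactants: 20 acetonide cycloheptenone
Product: 21 4β,6β-dihydroxy-5αH,7αH-guai-1(10)-en-8-one
Conditions: PPTS, MeOH, 40 °C
Reagents that add atoms: none
Why: Acid-catalysed transacetalisation to methanol frees the diol; the acid is kept weak so that the β,γ-alkene does not conjugate, C7 is not epimerised and the β-hydroxy ketone does not dehydrate.

Step 16
Reactants: 21 4β,6β-dihydroxy-5αH,7αH-guai-1(10)-en-8-one
Product: 22 5αH,7αH-guai-1(10)-ene-4β,6β,8α-triol
Conditions: Me4NBH(OAc)3, MeCN/AcOH (1:1), −25 °C
Reagents that add atoms: none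
Why: Evans–Saksena directed reduction: the O6-bound acetoxyborohydride should deliver hydride intramolecularly to the face of the C8 carbonyl syn to O6, so the new hydroxyl is anti to O6 (8α); this sets the last stereocentre.

Step 17
Reactants: 22 5αH,7αH-guai-1(10)-ene-4β,6β,8α-triol; 23 4-acetoxybenzoyl chloride
Product: 24 8α-(4-acetoxybenzoyloxy)-5αH,7αH-guai-1(10)-ene-4β,6β-diol
Conditions: 23 (1.1 equiv), pyridine, DMAP (cat.), CH2Cl2, −20 → 0 °C
Reagents that add atoms: none
Why: Nucleophile-catalysed acylation should distinguish the hydroxyls by hindrance: O4 is tertiary, O6 is flanked by the ring fusion and the cis isopropyl group, whereas O8 has a methylene neighbour and is trans to the isopropyl group.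

Step 18
Reactants: 24 8α-(4-acetoxybenzoyloxy)-5αH,7αH-guai-1(10)-ene-4β,6β-diol
Product: 25 8α-(4-hydroxybenzoyloxy)-5αH,7αH-guai-1(10)-ene-4β,6β-diol, i.e. (3S,3aS,4R,5S,6S)-3,4-dihydroxy-3,8-dimethyl-5-(propan-2-yl)-1,2,3,3a,4,5,6,7-octahydroazulen-6-yl 4-hydroxybenzoate
Conditions: pyrrolidine (2 equiv), CH2Cl2, 0 °C
Reagents that add atoms: none
Why: Aryl acetates are aminolysed far faster than an alkyl benzoate, and the freed phenol deactivates the remaining ester further, so the phenol should be unmasked without acyl migration.

## Compound list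

1 | 2-(3-chloropropyl)-2-methyl-1,3-dioxolane | ClCCCC1(C)OCCO1 | starting material
2 | [3-(2-methyl-1,3-dioxolan-2-yl)propyl]magnesium chloride | Cl[Mg]CCCC1(C)OCCO1 | intermediate
3 | 4-(2-methyl-1,3-dioxolan-2-yl)butanal | O=CCCCC1(C)OCCO1 | intermediate
4 | 2-methylidene-4-(2-methyl-1,3-dioxolan-2-yl)butanal | C=C(C=O)CCC1(C)OCCO1 | intermediate
5 | (4S)-4-benzyl-3-(3-methylbutanoyl)-1,3-oxazolidin-2-one | CC(C)CC(=O)N1[C@@H](Cc2ccccc2)COC1=O | starting material
6 | (4S)-4-benzyl-3-[(2R,3S)-4-methylidene-6-(2-methyl-1,3-dioxolan-2-yl)-2-(propan-2-yl)-3-(trimethylsilyloxy)hexanoyl]-1,3-oxazolidin-2-one | O=C1OC[C@H](Cc2ccccc2)N1C(=O)[C@H](C(C)C)[C@H](O[Si](C)(C)C)C(=C)CCC3(C)OCCO3 | intermediate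
7 | (4S)-4-benzyl-3-[(2R,3S)-3-hydroxy-4-methylidene-6-(2-methyl-1,3-dioxolan-2-yl)-2-(propan-2-yl)hexanoyl]-1,3-oxazolidin-2-one | O=C1OC[C@H](Cc2ccccc2)N1C(=O)[C@H](C(C)C)[C@H](O)C(=C)CCC3(C)OCCO3 | intermediate
8 | (2R,3S)-3-hydroxy-N-methoxy-N-methyl-4-methylidene-6-(2-methyl-1,3-dioxolan-2-yl)-2-(propan-2-yl)hexanamide | CON(C)C(=O)[C@H](C(C)C)[C@H](O)C(=C)CCC1(C)OCCO1 | intermediate
9 | (2R,3S)-3-(tert-butyldimethylsilyloxy)-N-methoxy-N-methyl-4-methylidene-6-(2-methyl-1,3-dioxolan-2-yl)-2-(propan-2-yl)hexanamide | CON(C)C(=O)[C@H](C(C)C)[C@H](O[Si](C)(C)C(C)(C)C)C(=C)CCC1(C)OCCO1 | intermediate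
10 | (4R,5S)-5-(tert-butyldimethylsilyloxy)-6-methylidene-8-(2-methyl-1,3-dioxolan-2-yl)-4-(propan-2-yl)oct-1-en-3-one | C=CC(=O)[C@H](C(C)C)[C@H](O[Si](C)(C)C(C)(C)C)C(=C)CCC1(C)OCCO1 | intermediate
11 | (4S,5R)-4-(tert-butyldimethylsilyloxy)-3-[2-(2-methyl-1,3-dioxolan-2-yl)ethyl]-5-(propan-2-yl)cyclopent-2-en-1-one | O=C1C=C(CCC2(C)OCCO2)[C@@H](O[Si](C)(C)C(C)(C)C)[C@H]1C(C)C | intermediate
12 | (4S,5R)-4-(tert-butyldimethylsilyloxy)-3-(3-oxobutyl)-5-(propan-2-yl)cyclopent-2-en-1-one | O=C1C=C(CCC(C)=O)[C@@H](O[Si](C)(C)C(C)(C)C)[C@H]1C(C)C | intermediate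
13 | isopropenylmagnesium bromide (prop-1-en-2-ylmagnesium bromide) | CC(=C)[Mg]Br | starting material
14 | bromomagnesium C5=C6 enolate of the conjugate adduct of 12 (ring B; 1α-isopropenyl, 1β-(3-oxobutyl), 7β-isopropyl, 8β-silyloxy) | C=C(C)[C@@]1(CCC(C)=O)C=C(O[Mg]Br)[C@H](C(C)C)[C@@H]1O[Si](C)(C)C(C)(C)C | intermediate
15 | cis-diquinane: 8β-(tert-butyldimethylsilyloxy)-4β-hydroxy-1α-isopropenyl-7β-isopropyl-4α-methyl-5αH-bicyclo[3.3.0]octan-6-one (guaiane numbers) | C=C(C)[C@@]12CC[C@](C)(O)[C@@H]1C(=O)[C@H](C(C)C)[C@@H]2O[Si](C)(C)C(C)(C)C | intermediate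
16 | cis-diquinane: 8β-(tert-butyldimethylsilyloxy)-1α-isopropenyl-7β-isopropyl-4α-methyl-5αH-bicyclo[3.3.0]octane-4β,6β-diol | C=C(C)[C@@]12CC[C@](C)(O)[C@@H]1[C@H](O)[C@H](C(C)C)[C@@H]2O[Si](C)(C)C(C)(C)C | intermediate
17 | 4β,6β-O-isopropylidene acetal of 16 (8β-silyl ether) | C=C(C)[C@@]12CC[C@](C)(OC3(C)C)[C@@H]1[C@H](O3)[C@H](C(C)C)[C@@H]2O[Si](C)(C)C(C)(C)C | intermediate
18 | cis-diquinane: 4β,6β-O-isopropylidene-1α-isopropenyl-7β-isopropyl-4α-methyl-5αH-bicyclo[3.3.0]octane-4β,6β,8β-triol (free 8β-OH) | C=C(C)[C@@]12CC[C@](C)(OC3(C)C)[C@@H]1[C@H](O3)[C@H](C(C)C)[C@@H]2O | intermediate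
19 | cis-diquinane ketone: 4β,6β-O-isopropylidene-4β,6β-dihydroxy-1α-isopropenyl-7β-isopropyl-4α-methyl-5αH-bicyclo[3.3.0]octan-8-one | C=C(C)[C@@]12CC[C@](C)(OC3(C)C)[C@@H]1[C@H](O3)[C@H](C(C)C)C2=O | intermediate
20 | 4β,6β-O-isopropylidene-4β,6β-dihydroxy-5αH,7αH-guai-1(10)-en-8-one | CC1=C2CC[C@](C)(OC3(C)C)[C@@H]2[C@H](O3)[C@H](C(C)C)C(=O)C1 | intermediate
21 | 4β,6β-dihydroxy-5αH,7αH-guai-1(10)-en-8-one | CC1=C2CC[C@](C)(O)[C@@H]2[C@H](O)[C@H](C(C)C)C(=O)C1 | intermediate
22 | 5αH,7αH-guai-1(10)-ene-4β,6β,8α-triol | CC1=C2CC[C@](C)(O)[C@@H]2[C@H](O)[C@H](C(C)C)[C@@H](O)C1 | intermediate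
23 | 4-acetoxybenzoyl chloride | CC(=O)Oc1ccc(cc1)C(Cl)=O | starting material
24 | 8α-(4-acetoxybenzoyloxy)-5αH,7αH-guai-1(10)-ene-4β,6β-diol | CC1=C2CC[C@](C)(O)[C@@H]2[C@H](O)[C@H](C(C)C)[C@@H](OC(=O)c2ccc(OC(C)=O)cc2)C1 | intermediate
25 | (3S,3aS,4R,5S,6S)-3,4-dihydroxy-3,8-dimethyl-5-(propan-2-yl)-1,2,3,3a,4,5,6,7-octahydroazulen-6-yl 4-hydroxybenzoate | CC1=C2CC[C@](C)(O)[C@@H]2[C@H](O)[C@H](C(C)C)[C@@H](OC(=O)c2ccc(O)cc2)C1 | target

## Step count and least certain steps

Total: 18 steps. Longest linear sequence: 18 steps (from 1; compounds 5, 13 and 23 are purchased).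

**Step 14 (key step).** The most likely failure is loss of material through decarbonylation of the acyl radical or through secondary photoreactions of 20, which is itself a β,γ-unsaturated ketone with abstractable γ-hydrogens. The photostationary state could also lie less far towards 20 than expected. Fallback, setting out from 18 and returning at 20: the potassium alkoxide of 18 (KH, 18-crown-6, THF) is a 2-alkenylcycloalkanolate. An alkoxide-accelerated 1,3-shift (heterolytic opening of C8–C1 to an aldehyde/allyl anion pair and re-closure at C9) would give the ring-expanded cycloheptenol F1. Dess–Martin oxidation of F1 gives 20. The bond changes are the same, but an ionic pair replaces the radical pair.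

**Step 9.** The first-formed C5 enolate may equilibrate to the C7 side and expel the silyloxy group. Conjugate addition at the β,β-disubstituted carbon next to two β-face substituents may also be slow enough for attack on the methyl ketone to compete. Fallback, from 12 back to 15: the cuprate addition is run with Me3SiCl present, so that the enolate is trapped at once as the silyl enol ether F2. Ring A is then closed in a separate TiCl4-mediated Mukaiyama aldol at −78 °C, which never generates a free basic enolate.

**Step 3.** Soft enolisation of the β-branched imide may be sluggish and the anti selectivity may erode, since this aldol is best established for less hindered acyl groups. Fallback, from 4 back to 10: D-proline-catalysed cross-aldol of isovaleraldehyde (donor) with 4 should give the anti β-hydroxy aldehyde F3 with the same C7/C8 configuration. Silylation (t-BuMe2SiOTf, 2,6-lutidine) gives the silyl ether F4, vinylmagnesium bromide gives the epimeric allylic alcohols F5, and Dess–Martin oxidation gives 10. This replaces auxiliary control by catalyst control and bypasses the Weinreb amide.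

**Step 17 (with step 16).** Acylation may be insufficiently selective between O8 and O6, or go on to the bis-ester, and any shortfall in the anti selectivity of step 16 shows up here as well. Fallback, from 20 back to 24: with the acetonide still in place, LiBH(s-Bu)3 should add hydride to C8 from the α face, anti to the isopropyl group, giving the 8β-alcohol F6. Mitsunobu esterification of F6 with 4-acetoxybenzoic acid (PPh3, diisopropyl azodicarboxylate) inverts C8 and gives the 8α-ester acetonide F7. No choice between hydroxyls arises because O4 and O6 are tied up. PPTS in MeOH then removes the acetonide to give 24.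

## Further compounds

F1 | step 14 | 4β,6β-O-isopropylidene-5αH,7αH-guai-1(10)-ene-4β,6β,8-triol (C8 epimers) | CC1=C2CC[C@](C)(OC3(C)C)[C@@H]2[C@H](O3)[C@H](C(C)C)C(O)C1
F2 | step 9 | trimethylsilyl enol ether (C5=C6) of the conjugate adduct of 12 | C=C(C)[C@@]1(CCC(C)=O)C=C(O[Si](C)(C)C)[C@H](C(C)C)[C@@H]1O[Si](C)(C)C(C)(C)C
F3 | step 3 | (2R,3S)-3-hydroxy-4-methylidene-6-(2-methyl-1,3-dioxolan-2-yl)-2-(propan-2-yl)hexanal | O=C[C@H](C(C)C)[C@H](O)C(=C)CCC1(C)OCCO1
F4 | step 3 | (2R,3S)-3-(tert-butyldimethylsilyloxy)-4-methylidene-6-(2-methyl-1,3-dioxolan-2-yl)-2-(propan-2-yl)hexanal | O=C[C@H](C(C)C)[C@H](O[Si](C)(C)C(C)(C)C)C(=C)CCC1(C)OCCO1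
F5 | step 3 | 5-(tert-butyldimethylsilyloxy)-6-methylidene-8-(2-methyl-1,3-dioxolan-2-yl)-4-(propan-2-yl)oct-1-en-3-ol (C3 epimers; C4 and C5 as in 10) | C=CC(O)[C@H](C(C)C)[C@H](O[Si](C)(C)C(C)(C)C)C(=C)CCC1(C)OCCO1
F6 | step 17 | 4β,6β-O-isopropylidene-5αH,7αH-guai-1(10)-ene-4β,6β,8β-triol | CC1=C2CC[C@](C)(OC3(C)C)[C@@H]2[C@H](O3)[C@H](C(C)C)[C@H](O)C1
F7 | step 17 | 8α-(4-acetoxybenzoyloxy)-4β,6β-O-isopropylidene-5αH,7αH-guai-1(10)-ene-4β,6β-diol | CC1=C2CC[C@](C)(OC3(C)C)[C@@H]2[C@H](O3)[C@H](C(C)C)[C@@H](OC(=O)c3ccc(OC(C)=O)cc3)C1
A1 | alternative 1 | 1-diazo-4-[4-methoxy-2-methyl-5-(propan-2-yl)phenyl]butan-2-one | [N-]=[N+]=CC(=O)CCc1cc(C(C)C)c(OC)cc1C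
A2 | alternative 1 | dihydroazulenone (C4 ketone, C8 methyl enol ether, 5-H stereocentre) | CC1=C2CCC(=O)[C@@H]2C=C(C(C)C)C(OC)=C1
A3 | alternative 2 | allenyne: 6-(triethylsilyloxy)-8-(tert-butyldimethylsilyloxy)-7-isopropyl chain from but-2-ynyl terminus to 1,1-disubstituted allene | CC#C[C@H](O[Si](CC)(CC)CC)[C@H](C(C)C)[C@@H](O[Si](C)(C)C(C)(C)C)CC(C)=C=C
A4 | alternative 2 | bicyclo[5.3.0]decadienone (C3 ketone, C4=C5 and C1=C10 alkenes) | CC1=C2CC(=O)C(C)=C2[C@H](O[Si](CC)(CC)CC)[C@H](C(C)C)[C@@H](O[Si](C)(C)C(C)(C)C)C1
A5 | alternative 3 | methyl diazo[3-methyl-3-(triethylsilyloxy)cyclopent-1-en-1-yl]acetate | COC(=O)C(=[N+]=[N-])C1=C[C@@](C)(O[Si](CC)(CC)CC)CC1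
A6 | alternative 3 | tert-butyl(dimethyl)[(2-isopropylbuta-1,3-dien-1-yl)oxy]silane | C=CC(C(C)C)=CO[Si](C)(C)C(C)(C)C
A7 | alternative 3 | cycloheptadiene ester (C10 methyl ester, C1=C10 and C7=C8 alkenes) | COC(=O)C1=C2CC[C@](C)(O[Si](CC)(CC)CC)[C@@H]2[C@H](O[Si](C)(C)C(C)(C)C)C(C(C)C)=CC1
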